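In a one-step world each X charged ends as one Q, so I set the ceiling for Q in the flask at 70.0 %. But D holds two X, so the highest D reading, 8.1 %, taken as lasting, gave a rough floor of 53.8 %.

the same everywhere: L 0.30 M

| flask | X | J | remark | time |
|---|---|---|---|---|
| red | 0.70 equiv | 1.3 equiv (fed, over 12 min) | run made earlier; the fed solution adds 0.25 times the starting volume |  |
| violet | 0.70 equiv | 3 equiv (fed, over 12 min) | run made earlier; the fed solution adds 0.25 times the starting volume |  |
| flask | 0.700 equiv | 2.00 equiv (fed, over 12 min) | the fed solution adds 0.25 times the starting volume | 1.5 h |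

| run | time / min | D / % | Q / % |
|---|---|---|---|
| red | 8.00 | 4.5 | 24.8 |
| red | 20.0 | 6.7 | 45.6 |
| red | 40.0 | 5.2 | 52.0 |
| red | 60.0 | 8.1 | 57.0 |
| red | 80.0 | 5.0 | 58.5 |
| red | 120 | 7.9 | 58.5 |
| violet | 8.00 | 6.1 | 27.6 |
| violet | 20.0 | 5.0 | 43.3 |
| violet | 40.0 | 5.7 | 54.6 |
| violet | 60.0 | 7.9 | 55.2 |
| violet | 80.0 | 4.6 | 58.6 |
| violet | 120 | 4.2 | 57.3 |

(each reading ± 1 percentage point)

- every charge counts on the volume at the start, and the solution that is fed holds the whole dose
- the numbers in the tables scatter by 1 percentage point (one standard deviation)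
- what may be going on: L + X -> J + E; E + X -> J + D; D + X <-> J + Z; E -> Q; L <-> G

1. how much D there is at 1.5 h, in percent of the L charged
2. how much Q there is at 1.5 h, in percent of the L charged
3. amount of D if the flask were left three thousand times as long, in percent of the L charged

To tighten the bracket, I treated D as a small correction to the ceiling. The flask's J charge lies between those of the two runs, so I averaged the D readings of both from 40.0 min on and got 6.07 %. With X as the limiting reagent and Z neglected, the X ledger, meaning the X charged less two X for each D, put Q at 57.9 %. The Q readings from 80.0 min on, which are separate numbers, averaged 58.2 %. I committed to those values, with D staying near 6.07 % when left longer.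

The forecast said “Neither run shows a real effect of J”. It gave D 6 % (4.8 % to 7.3 %), Q 58 % (56 % to 60 %) and long-term D 6.3 % (4.8 % to 8.5 %). Its Q lay inside my bracket, below the ceiling.

The flask gave D 5.51 %, Q 57.4 % and, left far longer, D 5.76 %, each inside the forecast's range.

    L + X → J + E (k = 0.621 L mol⁻¹ min⁻¹)
    E + X → J + D (k = 0.436 L mol⁻¹ min⁻¹)
    D + X ⇌ J + Z (K = 5.32, k = 0.0450 L mol⁻¹ min⁻¹)
    E → Q (k = 0.304 min⁻¹)
    L ⇌ G (K = 0.471, k = 0.0465 min⁻¹)

With the flask's own D, the ledger read 59.0 %, while X stood at 1.1 % of its charge and Z at 0.249 %. A neighbouring flask, charged at 0.75 M of L with the equivalents held, gave D 9.28 %, above the forecast's high end. Taking two points of Q for each extra point of D, the ledger read 51.5 %, and Q in that flask stood at 51.0 %.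

All runs come from a simulation for substances that don't exist.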